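The six-membered quinone ring is taken apart completely and rebuilt in one [3+2+1] benzannulation of a chromium carbene, an alkyne and one CO ligand. The step exploits the 1,2,4,5-tetraoxygenated ring (C1/C4 carbonyls, C2/C5 hydroxyls), whose hexadecyl-bearing C3 lies between two oxygenated carbons while C6 is the only CH. C4 arrives as a methoxycarbene carbon, C5–C6 as its 1-ethoxyvinyl group, C2–C3 as the silyl ynol ether of 1-octadecyne, and C1 as CO. The precursors are therefore pentacarbonyl[(1-ethoxyethenyl)(methoxy)carbene]chromium and 1-(triisopropylsilyloxy)octadec-1-yne; oxidative demethylation and hydrolysis of the resulting 4-methoxyphenol complete the synthesis.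

Key step: step 3

Remark: the target has no stereocentre. It is treated as the drawn 2,5-dihydroxy-1,4-benzoquinone tautomer, and the ring numbering given above is used throughout.

Step 1
Reactants: 1 ethyl vinyl ether; 2 hexacarbonylchromium
Product: 5 pentacarbonyl[(1-ethoxyethenyl)(methoxy)carbene]chromium, via 1-ethoxyvinyllithium 3 (not isolated), via lithium pentacarbonyl(2-ethoxyprop-2-enoyl)chromate 4 (not isolated)
Conditions: t-BuLi, THF, −78 to 0 °C; Cr(CO)6, THF, 0 °C to rt; evaporate; Me3OBF4, CH2Cl2, 0 °C
Reagents that add atoms: trimethyloxonium tetrafluoroborate, C[O+](C)C.F[B-](F)(F)F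
Why: Fischer-type alkoxycarbene synthesis, in which the α-lithiated enol ether adds to a CO ligand and the acyl chromate oxygen is methylated under anhydrous conditions after removal of excess 1, as is established for cyclic 2-oxacycloalkenyllithium reagents.

Step 2
Reactants: 6 1-octadecyne
Product: 9 1-(triisopropylsilyloxy)octadec-1-yne, via lithium octadec-1-yn-1-ide 7 (not isolated), via lithium octadec-1-yn-1-olate 8 (not isolated)
Conditions: LiN(SiMe3)2, THF, −78 °C; LiOOt-Bu (from t-BuOOH + LiN(SiMe3)2), THF, −78 to 0 °C; iPr3SiOSO2CF3, −78 to 0 °C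
Reagents that add atoms: tert-butyl hydroperoxide, CC(C)(C)OO; triisopropylsilyl trifluoromethanesulfonate, CC(C)[Si](OS(=O)(=O)C(F)(F)F)(C(C)C)C(C)C
Why: Oxidation of a lithium acetylide to the ynolate by electrophilic oxygen transfer from lithium tert-butyl peroxide, followed by O-silylation with a bulky silyl triflate, is the established route to isolable triisopropylsilyl ynol ethers.

Step 3
Reactants: 5 pentacarbonyl[(1-ethoxyethenyl)(methoxy)carbene]chromium; 9 1-(triisopropylsilyloxy)octadec-1-yne
Product: 11 5-ethoxy-3-hexadecyl-4-methoxy-2-(triisopropylsilyloxy)phenol, via tricarbonyl(η6-phenol)chromium complex 10 (not isolated)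
Conditions: 9 (1.3 equiv), degassed THF, 50 °C, Ar; then air, rt, filtration through SiO2
Reagents that add atoms: none
Why: Proposed new method: loss of a cis CO from the zerovalent chromium centre of 5 lets 9 bind and insert into the Cr=C bond (C3–C4), the chromium-bound silyloxycarbene carbon then migrates to a CO ligand (C1–C2), and the resulting chromium-bound dienylketene closes between the ketene carbon and the vinyl CH2 (C1–C6) before tautomerising to the phenol, which stays bound as complex 10 until air releases 11. The closest known reaction type is the Dötz benzannulation of alkenyl(alkoxy)carbene pentacarbonylchromium complexes with carbon-substituted alkynes, established for cyclic 2-oxacycloalkenyl carbenes but not for a silyloxyalkyne or for this acyclic 1-alkoxyvinyl carbene. The single carbocyclic six-membered ring is closed by a thermal 6π electrocyclisation of the dienylketene. No stereocentre is created. The step needs the hexadecyl carbon of 9 to bond to the carbene carbon, which the polarisation of the ynol ether (nucleophilic carbon at the alkyl end, electrophilic carbene carbon) and the preference of the bulky iPr3SiO group for the position next to the incoming CO should both secure. It also needs CO insertion to outrun four- or five-membered ring closure and simple accumulation of the inserted carbene, which the weak donor ability of a silyl ether oxygen (compared with the amino groups known to stall this step) should allow.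

Step 4
Reactants: 11 5-ethoxy-3-hexadecyl-4-methoxy-2-(triisopropylsilyloxy)phenol
Product: 12 5-ethoxy-3-hexadecyl-2-(triisopropylsilyloxy)-1,4-benzoquinone
Conditions: (NH4)2Ce(NO3)6 (2.2 equiv), MeCN/THF/H2O, 0 °C, short contact
Reagents that add atoms: water, O
Why: Oxidative demethylation of a 4-methoxyphenol by tetravalent cerium (two one-electron oxidations, water addition at C4, loss of methanol) is the standard conversion of such benzannulation products into para-quinones, and short contact at 0 °C should spare the silyl group, whose partial loss would in any case converge in step 5.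

Step 5
Reactants: 12 5-ethoxy-3-hexadecyl-2-(triisopropylsilyloxy)-1,4-benzoquinone
Product: 14 3-hexadecyl-2,5-dihydroxy-1,4-benzoquinone, via disodium 3-hexadecyl-1,4-benzoquinone-2,5-bis(olate) 13 (not isolated)
Conditions: NaOH (aq), EtOH/THF, Ar, rt to 50 °C; then HCl (aq) to pH 2
Reagents that add atoms: sodium hydroxide, [Na+].[OH-]
Why: Vinylogous ester hydrolysis, in which hydroxide displaces ethoxide at C5 by addition–elimination and cleaves the silyl vinylogous ester at C2 to give the stabilised dianion that acid protonates, is the established final step for 2,5-dioxygenated 3-alkylbenzoquinones.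

Compound list
1 | ethyl vinyl ether | C=COCC | starting material
2 | hexacarbonylchromium | O=C=[Cr](=C=O)(=C=O)(=C=O)(=C=O)=C=O | starting material
3 | 1-ethoxyvinyllithium | [Li]C(=C)OCC | intermediate, not isolated
4 | lithium pentacarbonyl(2-ethoxyprop-2-enoyl)chromate | [Li+].[O-]C(C(=C)OCC)=[Cr](=C=O)(=C=O)(=C=O)(=C=O)=C=O | intermediate, not isolated
5 | pentacarbonyl[(1-ethoxyethenyl)(methoxy)carbene]chromium | COC(C(=C)OCC)=[Cr](=C=O)(=C=O)(=C=O)(=C=O)=C=O | intermediate
6 | 1-octadecyne | CCCCCCCCCCCCCCCCC#C | starting material
7 | lithium octadec-1-yn-1-ide | CCCCCCCCCCCCCCCCC#C[Li] | intermediate, not isolated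
8 | lithium octadec-1-yn-1-olate | CCCCCCCCCCCCCCCCC#C[O-].[Li+] | intermediate, not isolated
9 | 1-(triisopropylsilyloxy)octadec-1-yne | CCCCCCCCCCCCCCCCC#CO[Si](C(C)C)(C(C)C)C(C)C | intermediate
10 | tricarbonyl[η6-5-ethoxy-3-hexadecyl-4-methoxy-2-(triisopropylsilyloxy)phenol]chromium | CCCCCCCCCCCCCCCCc1c(OC)c(OCC)cc(O)c1O[Si](C(C)C)(C(C)C)C(C)C.O=C=[Cr](=C=O)=C=O | intermediate, not isolated
11 | 5-ethoxy-3-hexadecyl-4-methoxy-2-(triisopropylsilyloxy)phenol | CCCCCCCCCCCCCCCCc1c(OC)c(OCC)cc(O)c1O[Si](C(C)C)(C(C)C)C(C)C | intermediate
12 | 5-ethoxy-3-hexadecyl-2-(triisopropylsilyloxy)cyclohexa-2,5-diene-1,4-dione | CCCCCCCCCCCCCCCCC1=C(O[Si](C(C)C)(C(C)C)C(C)C)C(=O)C=C(OCC)C1=O | intermediate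
13 | disodium 3-hexadecyl-1,4-benzoquinone-2,5-bis(olate) | CCCCCCCCCCCCCCCCC1=C([O-])C(=O)C=C([O-])C1=O.[Na+].[Na+] | intermediate, not isolated
14 | 3-hexadecyl-2,5-dihydroxycyclohexa-2,5-diene-1,4-dione | CCCCCCCCCCCCCCCCC1=C(O)C(=O)C=C(O)C1=O | target

Total step count: 5
Longest linear sequence: 4 steps (step 1 or step 2, then steps 3, 4 and 5)

Steps most likely to fail

Step 3. After the regioselective alkyne insertion, CO insertion at the donor-stabilised silyloxycarbene carbon may be too slow. The intermediate could then be diverted to four- or five-membered ring closure, or accumulate and decompose, while the ynol ether oligomerises on heating. The fallback uses known chemistry, sets out from 6 and 5, and rejoins the route at 13. It carries the C2 oxygen through the annulation as boron.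
- Lithiation of 6 (n-BuLi, THF, −78 °C), borylation with 2-isopropoxy-4,4,5,5-tetramethyl-1,3,2-dioxaborolane and quenching with HCl in Et2O should give 4,4,5,5-tetramethyl-2-(octadec-1-yn-1-yl)-1,3,2-dioxaborolane F1.
- Benzannulation of 5 with F1 (THF, 45–50 °C) uses an established alkyne class for this reaction. The boronate is expected to behave as the large substituent and to take the position next to the CO-derived carbon. This should give the tricarbonyl(η6-arene)chromium complex of the boronate phenol F2 and, after exposure to air, 5-ethoxy-3-hexadecyl-4-methoxy-2-(4,4,5,5-tetramethyl-1,3,2-dioxaborolan-2-yl)phenol F3.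
- Oxidation of the C–B bond (NaBO3·4H2O, THF/H2O) would give 5-ethoxy-3-hexadecyl-4-methoxybenzene-1,2-diol F4.
- Ag2O (Et2O, Na2SO4) would oxidise this to the ortho-quinone 5-ethoxy-3-hexadecyl-4-methoxycyclohexa-3,5-diene-1,2-dione F5.
- Aqueous NaOH hydrolysis of the two vinylogous ester groups of F5 leads to the dianion 13, which is acidified to 14 as in step 5.

Step 1. The acid-labile, electron-rich enol ether may be lost, or may oligomerise cationically, during O-methylation with a strongly electrophilic oxonium salt. Incomplete lithiation would also let residual t-BuLi attack Cr(CO)6. The fallback sets out from 4 and rejoins at 5. It installs the methoxy group by substitution at the carbene carbon instead of O-alkylation.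
- Cation exchange of 4 with Me4NBr in degassed water should precipitate tetramethylammonium pentacarbonyl(2-ethoxyprop-2-enoyl)chromate F6, which can be recrystallised and stored.
- Acetyl bromide (CH2Cl2, −40 °C) converts it into the acyloxycarbene complex pentacarbonyl[(acetyloxy)(1-ethoxyethenyl)carbene]chromium F7, which is not isolated.
- Methanol (−40 to 0 °C) then displaces acetate by addition–elimination to give 5.

Step 4. Under the strongly acidic one-electron oxidation, premature loss of the silyl group followed by over-oxidation or nitration of the very electron-rich ring may erode the material. The fallback sets out from 11 and rejoins at 12. It uses a two-electron hypervalent iodine oxidation instead.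
- PhI(OAc)2 in MeOH/CH2Cl2 at 0 °C should trap the phenoxenium ion at C4 as the quinone monoketal 5-ethoxy-3-hexadecyl-4,4-dimethoxy-2-(triisopropylsilyloxy)cyclohexa-2,5-dien-1-one F8.
- Dilute aqueous oxalic acid in THF then hydrolyses the ketal to 12.

Further compounds
F1 | step 3 | 4,4,5,5-tetramethyl-2-(octadec-1-yn-1-yl)-1,3,2-dioxaborolane | CCCCCCCCCCCCCCCCC#CB1OC(C)(C)C(C)(C)O1
F2 | step 3 | tricarbonyl[η6-5-ethoxy-3-hexadecyl-4-methoxy-2-(4,4,5,5-tetramethyl-1,3,2-dioxaborolan-2-yl)phenol]chromium | CCCCCCCCCCCCCCCCc1c(OC)c(OCC)cc(O)c1B1OC(C)(C)C(C)(C)O1.O=C=[Cr](=C=O)=C=O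
F3 | step 3 | 5-ethoxy-3-hexadecyl-4-methoxy-2-(4,4,5,5-tetramethyl-1,3,2-dioxaborolan-2-yl)phenol | CCCCCCCCCCCCCCCCc1c(OC)c(OCC)cc(O)c1B1OC(C)(C)C(C)(C)O1
F4 | step 3 | 5-ethoxy-3-hexadecyl-4-methoxybenzene-1,2-diol | CCCCCCCCCCCCCCCCc1c(OC)c(OCC)cc(O)c1O
F5 | step 3 | 5-ethoxy-3-hexadecyl-4-methoxycyclohexa-3,5-diene-1,2-dione | CCCCCCCCCCCCCCCCC1=C(OC)C(OCC)=CC(=O)C1=O
F6 | step 1 | tetramethylammonium pentacarbonyl(2-ethoxyprop-2-enoyl)chromate | C[N+](C)(C)C.[O-]C(C(=C)OCC)=[Cr](=C=O)(=C=O)(=C=O)(=C=O)=C=O
F7 | step 1 | pentacarbonyl[(acetyloxy)(1-ethoxyethenyl)carbene]chromium | CC(=O)OC(C(=C)OCC)=[Cr](=C=O)(=C=O)(=C=O)(=C=O)=C=O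
F8 | step 4 | 5-ethoxy-3-hexadecyl-4,4-dimethoxy-2-(triisopropylsilyloxy)cyclohexa-2,5-dien-1-one | CCCCCCCCCCCCCCCCC1=C(O[Si](C(C)C)(C(C)C)C(C)C)C(=O)C=C(OCC)C1(OC)OC
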